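**Retrosynthetic overview**
1. Target 20 comes from phenol 19 by cleavage of its ten methyl ethers with BBr3.
2. The route rests on central ring B, which bears oxygen on five carbons (B1 O–ring A, B2 H, B3 OH, B4 O–ring C, B5 OH, B6 O–ring D). Each ether carbon can arrive already oxygenated inside a two-carbon aryloxy unit.
3. Ring B is cut at B2–B3, B1–B6 and B3–B4 into vinylketene 15 (from acid chloride 14: C1→B3, C2→B6, C3→B5, C4→B4) and ethynyl ether 13 (CH→B2, C–O→B1).
4. 14 comes from self-Claisen condensation of aryloxyacetate 3 (rings C and D are identical), enol O-methylation, saponification and chlorination. 13 comes from 2,4,6-trimethoxyphenol and trichloroethylene.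
5. Rings A, C and D are bought; ring B is the only ring formed, in step 8.

Key step: step 8

Assumption: the target has no stereocentre and is achiral, so no enantiocontrol is needed; 5, 6 and 14 are drawn as the Z isomers, but this geometry is lost at vinylketene 15, so either isomer serves.

**Step 1**
Reactants: 1 3,4,5-trimethoxyphenol; 2 methyl bromoacetate
Product: 3 methyl 2-(3,4,5-trimethoxyphenoxy)acetate
Conditions: K2CO3, acetone, reflux
Reagents that add atoms: none
Why: Williamson ether synthesis, in which the phenoxide of 1 displaces bromide from the activated α-bromo ester by SN2.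

**Step 2**
Reactants: 3 methyl 2-(3,4,5-trimethoxyphenoxy)acetate (2 equiv)
Product: 4 methyl 3-oxo-2,4-bis(3,4,5-trimethoxyphenoxy)butanoate (racemic, enolisable)
Conditions: NaH (0.6 equiv), cat. MeOH, THF, 0 °C → 50 °C; 1 M HCl
Reagents that add atoms: none
Why: Self-Claisen condensation, in which the enolate of one molecule of 3 acylates a second and irreversible deprotonation of the doubly activated C2–H of the β-keto ester drives the equilibrium, as in the classical self-condensation of aryloxyacetates.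

**Step 3**
Reactants: 4 methyl 3-oxo-2,4-bis(3,4,5-trimethoxyphenoxy)butanoate
Product: 5 methyl (Z)-3-methoxy-2,4-bis(3,4,5-trimethoxyphenoxy)but-2-enoate
Conditions: K2CO3, Me2SO4, DMF, 0 °C → rt
Reagents that add atoms: dimethyl sulfate, COS(=O)(=O)OC
Why: O-alkylation of a β-keto ester enolate, favoured by a hard methylating agent in a dipolar aprotic solvent and by the fact that C-methylation would make the aryloxy-bearing C2 quaternary.

**Step 4**
Reactants: 5 methyl (Z)-3-methoxy-2,4-bis(3,4,5-trimethoxyphenoxy)but-2-enoate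
Product: 6 (Z)-3-methoxy-2,4-bis(3,4,5-trimethoxyphenoxy)but-2-enoic acid
Conditions: LiOH·H2O, THF/MeOH/H2O, rt; 1 M HCl to pH 3, 0 °C
Reagents that add atoms: lithium hydroxide, [Li+].[OH-]
Why: Ester saponification (BAc2), in which the carboxylate formed resists conjugate attack, methanol as cosolvent makes any exchange at the methoxy-bearing carbon degenerate, and cold acidification to pH 3 spares the enol ether.

**Step 5**
Reactants: 7 2,4,6-trimethoxyphenol; 8 trichloroethylene
Product: 10 2-{[(E)-1,2-dichloroethenyl]oxy}-1,3,5-trimethoxybenzene, via dichloroacetylene 9 (not isolated)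
Conditions: K2CO3, DMF, 70 °C
Reagents that add atoms: none
Why: Base turns trichloroethylene into dichloroacetylene 9, to which the phenoxide adds in anti fashion to give the (E)-1,2-dichlorovinyl ether, the standard entry to ynol ethers.

**Step 6**
Reactants: 10 2-{[(E)-1,2-dichloroethenyl]oxy}-1,3,5-trimethoxybenzene
Product: 13 2-(ethynyloxy)-1,3,5-trimethoxybenzene, via 2-[(chloroethynyl)oxy]-1,3,5-trimethoxybenzene 11 (not isolated), via lithium (2,4,6-trimethoxyphenoxy)acetylide 12 (not isolated)
Conditions: n-BuLi (2.2 equiv), Et2O, −78 → −40 °C; H2O, −78 °C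
Reagents that add atoms: none
Why: Dichlorovinyl ether route to ynol ethers, in which n-BuLi eliminates HCl to chloroalkyne 11, a second equivalent effects chlorine–lithium exchange to acetylide 12, and cold protonation gives the terminal aryl ynol ether, which should be kept cold in solution and used promptly.

**Step 7**
Reactants: 6 (Z)-3-methoxy-2,4-bis(3,4,5-trimethoxyphenoxy)but-2-enoic acid
Product: 14 (Z)-3-methoxy-2,4-bis(3,4,5-trimethoxyphenoxy)but-2-enoyl chloride
Conditions: 1-chloro-N,N,2-trimethylprop-1-en-1-amine (1.1 equiv), CH2Cl2, 0 °C → rt; concentrate, use crude at once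
Reagents that add atoms: 1-chloro-N,N,2-trimethylprop-1-en-1-amine (Ghosez reagent), CC(C)=C(Cl)N(C)C
Why: Acid chloride formation with an α-chloroenamine under neutral conditions, which generates neither HCl nor a Vilsmeier-type electrophile and so should spare the enol ether and the electron-rich aryl rings.

**Step 8**
Reactants: 14 (Z)-3-methoxy-2,4-bis(3,4,5-trimethoxyphenoxy)but-2-enoyl chloride; 13 2-(ethynyloxy)-1,3,5-trimethoxybenzene
Product: 19 3-methoxy-5-(2,4,6-trimethoxyphenoxy)-2,4-bis(3,4,5-trimethoxyphenoxy)phenol, via 3-methoxy-2,4-bis(3,4,5-trimethoxyphenoxy)buta-1,3-dien-1-one 15 (not isolated), via 4-[1-methoxy-2-(3,4,5-trimethoxyphenoxy)ethenyl]-3-(2,4,6-trimethoxyphenoxy)-4-(3,4,5-trimethoxyphenoxy)cyclobut-2-en-1-one 16 (not isolated), via (3Z)-5-methoxy-3-(2,4,6-trimethoxyphenoxy)-4,6-bis(3,4,5-trimethoxyphenoxy)hexa-1,3,5-trien-1-one 17 (not isolated), via 5-methoxy-3-(2,4,6-trimethoxyphenoxy)-4,6-bis(3,4,5-trimethoxyphenoxy)cyclohexa-2,4-dien-1-one 18 (not isolated)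
Conditions: Et3N (2 equiv), 13 (1.5 equiv), toluene, 14 added over 4 h at 40 °C; filter; 100 °C
Reagents that add atoms: none
Why: Proposed new method: Et3N removes HCl from 14 across C4/C1 (there is no α-hydrogen) to give vinylketene 15, whose electrophilic ketene carbon bonds to the terminal carbon of ynol ether 13 and whose α-carbon bonds to the oxygen-bearing alkyne carbon in a polarity-matched [2+2] cycloaddition that forms B2–B3 and B1–B6 in cyclobutenone 16. On heating, conrotatory 4π opening of 16 cuts the old B3–B6 bond with the aryloxy donor on that carbon rotating outward and the enol-ether arm inward, so dienylketene 17 has its termini cis and closes ring B by thermal disrotatory 6π electrocyclisation (B3–B4) to dienone 18, which tautomerises to phenol 19. The closest known reaction type is the Danheiser benzannulation, in which vinylketenes from cyclobutenones or diazo ketones react with alkoxy- and siloxyalkynes through this same [2+2]/4π/6π cascade; amine dehydrochlorination of α,β-unsaturated acid chlorides to vinylketenes and [2+2] addition of in situ ketenes to alkoxyalkynes are each known, but their combination on a fully oxygenated vinylketene is not. No stereocentre is formed, and the C3=C4 geometry of 15 is irrelevant because that carbon becomes aromatic. The step needs regioselectivity (H at B2 next to the new hydroxyl), which the ketene/ynol ether polarity secures, and a direct [4+2] mode would give the same constitution because the two 3,4,5-trimethoxyphenoxy groups are identical. Adding 14 slowly to excess 13 at 40 °C and heating only after 14 is consumed should keep ketene dimerisation and O-acylation of 19 down, and the aryl ynol ether has no β-hydrogen and so cannot fragment by a retro-ene reaction.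

**Step 9**
Reactants: 19 3-methoxy-5-(2,4,6-trimethoxyphenoxy)-2,4-bis(3,4,5-trimethoxyphenoxy)phenol
Product: 20 5-(2,4,6-trihydroxyphenoxy)-2,4-bis(3,4,5-trihydroxyphenoxy)benzene-1,3-diol (CNP0304743.0)
Conditions: BBr3 (20 equiv), CH2Cl2, −78 °C → rt; MeOH then H2O, under Ar
Reagents that add atoms: none
Why: Lewis acid demethylation of aryl methyl ethers with BBr3, which cleaves O–CH3 bonds but not diaryl ether bonds, as is standard for permethylated phlorotannins, with the air-sensitive polyphenol worked up under argon.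

**Compound list**
1 | 3,4,5-trimethoxyphenol | COc1cc(O)cc(OC)c1OC | starting material
2 | methyl bromoacetate | COC(=O)CBr | starting material
3 | methyl 2-(3,4,5-trimethoxyphenoxy)acetate | COC(=O)COc1cc(OC)c(OC)c(OC)c1 | intermediate
4 | methyl 3-oxo-2,4-bis(3,4,5-trimethoxyphenoxy)butanoate (racemic) | COC(=O)C(Oc1cc(OC)c(OC)c(OC)c1)C(=O)COc1cc(OC)c(OC)c(OC)c1 | intermediate
5 | methyl (Z)-3-methoxy-2,4-bis(3,4,5-trimethoxyphenoxy)but-2-enoate | CO/C(COc1cc(OC)c(OC)c(OC)c1)=C(Oc1cc(OC)c(OC)c(OC)c1)/C(=O)OC | intermediate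
6 | (Z)-3-methoxy-2,4-bis(3,4,5-trimethoxyphenoxy)but-2-enoic acid | CO/C(COc1cc(OC)c(OC)c(OC)c1)=C(Oc1cc(OC)c(OC)c(OC)c1)/C(O)=O | intermediate
7 | 2,4,6-trimethoxyphenol | COc1cc(OC)c(O)c(OC)c1 | starting material
8 | trichloroethylene | ClC=C(Cl)Cl | starting material
9 | dichloroacetylene | ClC#CCl | intermediate (not isolated)
10 | 2-{[(E)-1,2-dichloroethenyl]oxy}-1,3,5-trimethoxybenzene | Cl/C=C(/Cl)Oc1c(OC)cc(OC)cc1OC | intermediate
11 | 2-[(chloroethynyl)oxy]-1,3,5-trimethoxybenzene | ClC#COc1c(OC)cc(OC)cc1OC | intermediate (not isolated)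
12 | lithium (2,4,6-trimethoxyphenoxy)acetylide | [Li]C#COc1c(OC)cc(OC)cc1OC | intermediate (not isolated)
13 | 2-(ethynyloxy)-1,3,5-trimethoxybenzene | C#COc1c(OC)cc(OC)cc1OC | intermediate
14 | (Z)-3-methoxy-2,4-bis(3,4,5-trimethoxyphenoxy)but-2-enoyl chloride | CO/C(COc1cc(OC)c(OC)c(OC)c1)=C(Oc1cc(OC)c(OC)c(OC)c1)/C(Cl)=O | intermediate
15 | 3-methoxy-2,4-bis(3,4,5-trimethoxyphenoxy)buta-1,3-dien-1-one (vinylketene, E/Z not defined) | O=C=C(Oc1cc(OC)c(OC)c(OC)c1)C(OC)=COc1cc(OC)c(OC)c(OC)c1 | intermediate (not isolated)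
16 | 4-[1-methoxy-2-(3,4,5-trimethoxyphenoxy)ethenyl]-3-(2,4,6-trimethoxyphenoxy)-4-(3,4,5-trimethoxyphenoxy)cyclobut-2-en-1-one (racemic) | O=C1C=C(Oc2c(OC)cc(OC)cc2OC)C1(Oc1cc(OC)c(OC)c(OC)c1)C(OC)=COc1cc(OC)c(OC)c(OC)c1 | intermediate (not isolated)
17 | (3Z)-5-methoxy-3-(2,4,6-trimethoxyphenoxy)-4,6-bis(3,4,5-trimethoxyphenoxy)hexa-1,3,5-trien-1-one (dienylketene) | O=C=C/C(Oc1c(OC)cc(OC)cc1OC)=C(Oc1cc(OC)c(OC)c(OC)c1)\C(OC)=COc1cc(OC)c(OC)c(OC)c1 | intermediate (not isolated)
18 | 5-methoxy-3-(2,4,6-trimethoxyphenoxy)-4,6-bis(3,4,5-trimethoxyphenoxy)cyclohexa-2,4-dien-1-one (racemic) | O=C1C=C(Oc2c(OC)cc(OC)cc2OC)C(Oc2cc(OC)c(OC)c(OC)c2)=C(OC)C1Oc1cc(OC)c(OC)c(OC)c1 | intermediate (not isolated)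
19 | 3-methoxy-5-(2,4,6-trimethoxyphenoxy)-2,4-bis(3,4,5-trimethoxyphenoxy)phenol | COc1cc(OC)c(Oc2cc(O)c(Oc3cc(OC)c(OC)c(OC)c3)c(OC)c2Oc2cc(OC)c(OC)c(OC)c2)c(OC)c1 | intermediate
20 | 5-(2,4,6-trihydroxyphenoxy)-2,4-bis(3,4,5-trihydroxyphenoxy)benzene-1,3-diol | Oc1cc(O)c(Oc2cc(O)c(Oc3cc(O)c(O)c(O)c3)c(O)c2Oc2cc(O)c(O)c(O)c2)c(O)c1 | target

**Totals**
Total step count: 9. Longest linear sequence: 7 steps (steps 1, 2, 3, 4, 7, 8, 9); the ynol ether branch (steps 5, 6) joins at step 8.

**Steps most likely to fail**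

Step 8. The vinylketene may dimerise or be consumed by the amine faster than it adds to the ynol ether, or γ-deprotonation of the donor-deactivated acid chloride may be too slow. The fallback uses known chemistry, sets out from 7 and 1, and comes back to the route at 20. Phenol 7 would be coupled with 1-bromo-2,4-difluoro-5-methoxybenzene F1 in an Ullmann ether synthesis (CuI, picolinic acid, K3PO4, DMSO, 90 °C) to give 2-(2,4-difluoro-5-methoxyphenoxy)-1,3,5-trimethoxybenzene F2. Lithiation between the two fluorines (LDA, THF, −78 °C) and formylation with DMF should give 2,6-difluoro-3-methoxy-5-(2,4,6-trimethoxyphenoxy)benzaldehyde F3. Double SNAr of both aldehyde-activated fluorides with 1 (2.2 equiv, K2CO3, DMF, 100 °C) should give 3-methoxy-5-(2,4,6-trimethoxyphenoxy)-2,6-bis(3,4,5-trimethoxyphenoxy)benzaldehyde F4. Dakin-type Baeyer–Villiger oxidation (mCPBA, CH2Cl2; then K2CO3, MeOH) should give 3-methoxy-5-(2,4,6-trimethoxyphenoxy)-2,6-bis(3,4,5-trimethoxyphenoxy)phenol F5, a regioisomer of 19 with the free hydroxyl at B5. Under the conditions of step 9 this gives 20.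

Step 7. The push–pull acid chloride may decompose on concentration, by acylation of an electron-rich ring or loss of the enol ether. The fallback sets out from 6 and comes back at 19. The acid would be activated in the presence of 13 with 2-chloro-1-methylpyridinium iodide and Et3N (CH2Cl2, then toluene, 100 °C), so that 1-methyl-2-{[(Z)-3-methoxy-2,4-bis(3,4,5-trimethoxyphenoxy)but-2-enoyl]oxy}pyridinium iodide F6 forms and eliminates to ketene 15 without the acid chloride ever accumulating.

Step 3. C-methylation at C2 may compete with O-methylation. The fallback sets out from 4 and comes back at 5. The ketone would be ketalised with trimethyl orthoformate (cat. TsOH, MeOH) to methyl 3,3-dimethoxy-2,4-bis(3,4,5-trimethoxyphenoxy)butanoate F7. Elimination of methanol towards the ester-activated C2–H (TMSOTf, i-Pr2NEt, CH2Cl2) should then give the conjugated enol ether.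

**Further compounds**
F1 | step 8 | 1-bromo-2,4-difluoro-5-methoxybenzene (purchased) | COc1cc(Br)c(F)cc1F
F2 | step 8 | 2-(2,4-difluoro-5-methoxyphenoxy)-1,3,5-trimethoxybenzene | COc1cc(Oc2c(OC)cc(OC)cc2OC)c(F)cc1F
F3 | step 8 | 2,6-difluoro-3-methoxy-5-(2,4,6-trimethoxyphenoxy)benzaldehyde | COc1cc(Oc2c(OC)cc(OC)cc2OC)c(F)c(C=O)c1F
F4 | step 8 | 3-methoxy-5-(2,4,6-trimethoxyphenoxy)-2,6-bis(3,4,5-trimethoxyphenoxy)benzaldehyde | COc1cc(Oc2c(OC)cc(OC)cc2OC)c(Oc2cc(OC)c(OC)c(OC)c2)c(C=O)c1Oc1cc(OC)c(OC)c(OC)c1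
F5 | step 8 | 3-methoxy-5-(2,4,6-trimethoxyphenoxy)-2,6-bis(3,4,5-trimethoxyphenoxy)phenol | COc1cc(Oc2c(OC)cc(OC)cc2OC)c(Oc2cc(OC)c(OC)c(OC)c2)c(O)c1Oc1cc(OC)c(OC)c(OC)c1
F6 | step 7 | 1-methyl-2-{[(Z)-3-methoxy-2,4-bis(3,4,5-trimethoxyphenoxy)but-2-enoyl]oxy}pyridinium iodide | CO/C(COc1cc(OC)c(OC)c(OC)c1)=C(Oc1cc(OC)c(OC)c(OC)c1)/C(=O)Oc1cccc[n+]1C.[I-]
F7 | step 3 | methyl 3,3-dimethoxy-2,4-bis(3,4,5-trimethoxyphenoxy)butanoate | COC(=O)C(Oc1cc(OC)c(OC)c(OC)c1)C(OC)(OC)COc1cc(OC)c(OC)c(OC)c1
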